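## The problem

8-Hydroxyluteolin 7-sulfate (24) is a flavone: a benzene ring A fused to a 4-pyranone ring C that carries a 3,4-dihydroxyphenyl ring B at C2. It has no stereocentre, so the difficulty lies in the substitution pattern and in telling five phenolic oxygens apart. Ring A bears oxygen at C5, C7 and C8 and hydrogen only at C6, and the sulfate must sit on O7 alone, next to the free O8 hydroxyl. The aryl hydrogen sulfate does not survive strong Lewis or Brønsted acids, and the unmasked 5,8-hydroquinone and the ring B catechol are oxidised by air in base. The last step must therefore be a neutral, reductive unmasking, and every oxygen except O7 has to carry the same kind of protecting group until then. The feature that allows a direct construction is that C5 and C8 carry para oxygens, with the oxygenated C7 and the unsubstituted C6 between them and with C4a and C8a shared with ring C. This is the pattern laid down when an alkoxycarbene carbon (C5), the two carbons of a terminal ynol ether (C6, C7) and one carbon monoxide ligand (C8) are joined across a pyranone C2=C3 bond (C8a, C4a) in a Dötz benzannulation. The annulation also delivers O5 as an ether and O8 as a free phenol, so the three oxygens of ring A emerge already differentiated.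

## Retrosynthesis

**24 from 23.** The free acid 24 is traced to its sodium salt 23, in which all four remaining hydroxyls are benzyl ethers. Only O–benzyl bonds are cut. Hydrogenolysis is chosen over acid- or Lewis-acid-labile groups because it is the one global deprotection an aryl sulfate salt tolerates. The forward reaction must cleave four benzyl ethers without touching the C2=C3 bond or the sulfate.

**23 from 22.** The S–O7 bond is cut. Precursor 22 has a single free hydroxyl, at C7, so sulfation needs no selectivity, which could not be relied on if O8 were also free.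

**22 from 21 and 20.** O7 must carry a group that is removed without touching benzyl ethers, and O8 must be benzylated beside it. A silyl ether on O7 would be the easiest to remove, but it could migrate to the neighbouring O8 phenoxide during benzylation, and the parent silyloxyethyne needed to introduce it is a sensitive reagent with a less routine preparation. A 2-(trimethylsilyl)ethyl ether keeps the fluoride lability, cannot migrate, and comes from an ynol ether that is accessible by standard chemistry. Thus 22 comes from 21 by fluoride-induced elimination, and 21 from phenol 20 by ordinary base-mediated benzylation.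

**20 from 14 and 19 (key disconnection).** Ring A is taken apart at C5–C6, C7–C8 and C8–C8a. This gives the pyranonyl(benzyloxy)carbene chromium complex 14, the ynol ether 19 and one carbon monoxide ligand of 14. Cutting ring C instead, at its C–O or C–acyl bonds, would require a 1,2,3,5-tetraoxygenated benzene with three differentiated oxygens, which is the hard part of the molecule. The chosen cut builds that pattern in one step from two simple partners and leaves O5 as a benzyl ether and O8 free. The forward reaction needs the alkyne to insert with its CH terminus on the carbene carbon, carbon monoxide insertion to follow, and the ketene to close onto pyranone C2.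

**14 from 12, and 12 from 8 and 9.** The carbene C–O(benzyl) bond is cut back to the acylchromate 12. Acylchromates are not benzylated cleanly by benzyl halides, so the benzyloxy group is planned to enter by alcohol exchange on a transient acyloxycarbene 13. The acyl–chromium bond is cut to the acid chloride 8 and hexacarbonylchromium 9 by way of the pentacarbonylchromate dianion 10 and its first acylation product 11. An organolithium route is excluded because a 3-lithio-4-pyranone would not survive.

**8 from 7, 6, 4 and 2.** The acid chloride 8 comes from acid 7 and its tert-butyl ester 6. The tert-butyl ester is chosen because a 4-pyranone-3-carboxylate opens at C2 under hydroxide, while acidolysis leaves ring and benzyl ethers intact. Pyranone 6 is cut at C4–C5 and O1–C2 to the enaminone 4 and the aroyl chloride 2: acylation of 4 at its acetyl methyl group gives the triketone 5, whose enol oxygen displaces the amino group. This places the carboxyl group at C3 without any regiochemical question. Enaminone 4 comes from tert-butyl 3-oxobutanoate 3, and 2 from 3,4-bis(benzyloxy)benzoic acid 1.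

**19 from 17, 15 and 16.** The ynol ether 19 is cut to the (E)-1,2-dichlorovinyl ether 17, made from 2-(trimethylsilyl)ethanol 15 and trichloroethylene 16. Elimination and chlorine–lithium exchange give the lithium alkoxyacetylide 18, which is protonated. A primary alkyl ynol ether was preferred to a tertiary one because it does not fragment to a ketene at the temperature of the annulation.

## Roads not taken

**Alternative 1:** aryne insertion into an arylpropiolic acid.
- **Cut:** ring C at C8a–O1, C4a–C4 and O1–C2.
- **Forward step:** fluoride (CsF) would release a 3,5-dialkoxybenzyne from 5-(allyloxy)-3-(benzyloxy)-2-(trimethylsilyl)phenyl trifluoromethanesulfonate A3. The carboxylate of 3-[3,4-bis(benzyloxy)phenyl]propiolic acid A2 would add to it, the acyl group would shift to the neighbouring aryne carbon, and the phenoxide would close onto the ynone to give 7-(allyloxy)-5-(benzyloxy)-2-[3,4-bis(benzyloxy)phenyl]-4H-chromen-4-one A1.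
- **Merits:** the road is convergent and needs no stoichiometric metal. Acid A2 is a simple, stable partner, and the alkoxy group next to the aryne of A3 steers the oxygen nucleophile to the distal carbon, which is the orientation a flavone needs.
- **Weak points:** flavone A1 has hydrogen at C8, so the most difficult oxygen of the target is still missing. A late C8 oxidation would have to be run on a ring whose other oxygens are already protected. Triflate A3 itself needs several steps with two differentiated ethers, and five-membered closure to an aurone competes with the six-membered closure that leads to A1.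
- **Comparison:** this road is better precedented for ring C. The chosen plan sets against this that it installs all of ring A, the C8 oxygen included, in one step.

**Alternative 2:** Moore ring expansion on a pyranone.
- **Cut:** C4a–C5, ring A being formed from a four-membered ring.
- **Forward step:** heating 4-{6-[3,4-bis(benzyloxy)phenyl]-4-oxo-4H-pyran-2-yl}-4-hydroxy-3-[(4-methoxybenzyl)oxy]cyclobut-2-en-1-one A5 would open it to a dienylketene. The ketene carbon closes onto pyranone C3 to give 2-[3,4-bis(benzyloxy)phenyl]-5,8-dihydroxy-7-(4-methoxybenzyloxy)-4H-chromen-4-one A4.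
- **Merits:** the step is thermal and metal-free, with unambiguous regiochemistry. The ketene closes onto the nucleophilic α-carbon of the enone, a better polarity match than closure onto C2 in the chosen plan. Hydroquinone A4 would reach the target by double benzylation, removal of the 4-methoxybenzyl group, sulfation and hydrogenolysis, so the endgame from A4 is as short as the one planned here.
- **Weak points:** cyclobutenone A5 requires a 2-metalated 6-aryl-4-pyranone to add to one carbonyl of an alkoxycyclobutenedione. Such an anion sits on a Michael acceptor and is expected to self-condense, and the addition must also be regioselective.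
- **Comparison:** the ring-forming step from A5 to A4 is probably the safer one. The chosen plan sets against it that both partners are made by routine chemistry and that no pyranone carbanion is needed.

**Alternative 3:** oxa-Michael closure onto a transient acylquinone.
- **Cut:** O1–C8a.
- **Forward step:** (NH4)2Ce(NO3)6 (tetravalent cerium) would oxidise the dimethoxyaryl ring of 1-[4-(allyloxy)-2,5-dimethoxyphenyl]-3-[3,4-bis(benzyloxy)phenyl]propane-1,3-dione A7 to an acylquinone. The diketone enol oxygen adds at C8a, and a reductive work-up gives 7-(allyloxy)-2-[3,4-bis(benzyloxy)phenyl]-5,8-dihydroxy-4H-chromen-4-one A6.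
- **Merits:** this is the shortest road. Diketone A7 comes from a Claisen condensation of simple aromatic building blocks, and hydroquinone A6 needs only benzylation and deallylation to reach the sulfation substrate.
- **Weak points:** the oxidant must choose the trialkoxy ring of A7 over the ring B catechol ether, the allyl group and the enolised diketone. The enol carbon can compete with the enol oxygen as nucleophile, and the hydroquinone A6 is re-oxidised unless the oxidant is metered exactly.
- **Comparison:** in step count this road is better. The chosen plan sets against it that no oxidant meets the electron-rich rings and that the oxidation level and positions of all ring A oxygens are fixed by the partners.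

Key step: step 10

## Remarks on the chemistry

- The target is taken as the free hydrogen sulfate as drawn. It is carried as the sodium salt 23 and set free with one equivalent of acid in the last operation.
- The enamine double bond of 4 and 5 has no defined configuration; it is lost on cyclisation.

## Route

Step 1
Reactants: 1 3,4-bis(benzyloxy)benzoic acid
Product: 2 3,4-bis(benzyloxy)benzoyl chloride
Conditions: (COCl)2, DMF (cat.), CH2Cl2, 0 °C → rt
Reagents that add atoms: oxalyl chloride, O=C(Cl)C(=O)Cl
Why: Standard acid chloride formation through the chloroiminium catalyst; aryl benzyl ethers are inert to these conditions.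

Step 2
Reactants: 3 tert-butyl 3-oxobutanoate
Product: 4 tert-butyl 2-[(dimethylamino)methylidene]-3-oxobutanoate
Conditions: Me2NCH(OMe)2, toluene, 60 °C
Reagents that add atoms: N,N-dimethylformamide dimethyl acetal, COC(OC)N(C)C
Why: Condensation of an amide acetal with the active methylene of a β-keto ester, a routine enaminone synthesis.

Step 3
Reactants: 4 tert-butyl 2-[(dimethylamino)methylidene]-3-oxobutanoate; 2 3,4-bis(benzyloxy)benzoyl chloride
Product: 6 tert-butyl 6-[3,4-bis(benzyloxy)phenyl]-4-oxo-4H-pyran-3-carboxylate, via acylated enaminone 5 (not isolated)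
Conditions: LiN(SiMe3)2 (2.2 equiv), THF, −78 °C; then 1 M HCl, Et2O, 0 °C → rt
Reagents that add atoms: none
Why: The vinylogous amide is deprotonated at its acetyl methyl group and C-acylated by the aroyl chloride (Claisen-type acylation of an enaminone anion); on acidification the enol oxygen of the new diketone displaces dimethylamine at the aminomethylidene carbon by addition–elimination and closes the 4-pyranone, a known route to 6-substituted 4-oxo-4H-pyran-3-carboxylates; the tert-butyl ester tolerates cold dilute aqueous acid.

Step 4
Reactants: 6 tert-butyl 6-[3,4-bis(benzyloxy)phenyl]-4-oxo-4H-pyran-3-carboxylate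
Product: 7 6-[3,4-bis(benzyloxy)phenyl]-4-oxo-4H-pyran-3-carboxylic acid
Conditions: CF3CO2H, CH2Cl2, 0 °C → rt
Reagents that add atoms: none
Why: Acidolysis of a tert-butyl ester frees the acid without the hydroxide that would open the pyranone at C2; aryl benzyl ethers survive brief exposure to this acid.

Step 5
Reactants: 7 6-[3,4-bis(benzyloxy)phenyl]-4-oxo-4H-pyran-3-carboxylic acid
Product: 8 6-[3,4-bis(benzyloxy)phenyl]-4-oxo-4H-pyran-3-carbonyl chloride
Conditions: 1-chloro-N,N,2-trimethylprop-1-en-1-amine, CH2Cl2, 0 °C → rt
Reagents that add atoms: 1-chloro-N,N,2-trimethylprop-1-en-1-amine, CC(C)=C(Cl)N(C)C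
Why: The α-chloroenamine converts acids into acid chlorides under neutral conditions, so neither the vinylogous ester carbonyl nor the benzyl ethers meet HCl; the crude chloride is used directly.

Step 6
Reactants: 9 hexacarbonylchromium; 8 6-[3,4-bis(benzyloxy)phenyl]-4-oxo-4H-pyran-3-carbonyl chloride
Product: 12 tetramethylammonium pentacarbonyl{[6-(3,4-bis(benzyloxy)phenyl)-4-oxo-4H-pyran-3-yl]carbonyl}chromate, via Na2Cr(CO)5 10 (not isolated), via sodium acylchromate 11 (not isolated)
Conditions: NaC10H8 (2 equiv), THF, −78 °C; then 8, −78 → 0 °C; then Me4NBr, H2O, rt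
Reagents that add atoms: tetramethylammonium bromide, C[N+](C)(C)C.[Br-]
Why: Two-electron reduction of Cr(CO)6 gives the pentacarbonylchromate dianion, which is acylated at chromium by acid chlorides, the established alternative to the organolithium route for acyl groups that cannot be made as carbanions; cation exchange gives a salt soluble in CH2Cl2 for the next step.

Step 7
Reactants: 12 tetramethylammonium pentacarbonyl{[6-(3,4-bis(benzyloxy)phenyl)-4-oxo-4H-pyran-3-yl]carbonyl}chromate
Product: 14 pentacarbonyl{(benzyloxy)[6-(3,4-bis(benzyloxy)phenyl)-4-oxo-4H-pyran-3-yl]methylidene}chromium, via acetoxycarbene complex 13 (not isolated)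
Conditions: AcBr, CH2Cl2, −40 °C; then BnOH, −40 → 0 °C
Reagents that add atoms: benzyl alcohol, OCc1ccccc1
Why: O-Acylation of the acylchromate gives a highly electrophilic acyloxycarbene whose acetate is displaced at the carbene carbon by the alcohol, the standard way to alkoxycarbene complexes that cannot be made with oxonium salts; the ring oxygen conjugated to the carbene through C2=C3 should stabilise 14.

Step 8
Reactants: 15 2-(trimethylsilyl)ethanol; 16 trichloroethylene
Product: 17 [2-{[(E)-1,2-dichloroethenyl]oxy}ethyl](trimethyl)silane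
Conditions: KH, THF, 0 °C → rt; then 16, −50 °C → rt
Reagents that add atoms: none
Why: The potassium alkoxide dehydrochlorinates trichloroethylene to dichloroacetylene and adds to it in an anti sense, the usual preparation of (E)-1,2-dichlorovinyl ethers from alcohols.

Step 9
Reactants: 17 [2-{[(E)-1,2-dichloroethenyl]oxy}ethyl](trimethyl)silane
Product: 19 [2-(ethynyloxy)ethyl](trimethyl)silane, via lithium alkoxyacetylide 18 (not isolated)
Conditions: n-BuLi (2.2 equiv), Et2O, −78 → −40 °C; then MeOH, −78 °C
Reagents that add atoms: none
Why: Elimination of HCl gives the chloroalkynyl ether, chlorine–lithium exchange gives the lithium alkoxyacetylide, and protonation gives the terminal ynol ether, the standard sequence from dichlorovinyl ethers; a primary alkyl ynol ether is stable far above the temperature used later.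

Step 10
Reactants: 14 pentacarbonyl{(benzyloxy)[6-(3,4-bis(benzyloxy)phenyl)-4-oxo-4H-pyran-3-yl]methylidene}chromium; 19 [2-(ethynyloxy)ethyl](trimethyl)silane
Product: 20 5-(benzyloxy)-2-[3,4-bis(benzyloxy)phenyl]-8-hydroxy-7-[2-(trimethylsilyl)ethoxy]-4H-chromen-4-one
Conditions: 19 (2 equiv), THF, 50 °C, Ar; then air, EtOAc, rt
Reagents that add atoms: none
Why: Proposed new method: thermal loss of one CO from 14 (possibly helped by transient coordination of the C4 carbonyl oxygen) opens a site for alkyne 19, which inserts into the chromium–carbene bond with its unsubstituted carbon bonded to the carbene carbon; CO insertion into the resulting oxygen-stabilised vinylcarbene gives a chromium-bound dienylketene, whose ketene carbon closes onto pyranone C2 by six-electron electrocyclisation (ring A, six-membered, the pyranone C2=C3 bond being held s-cis to the carbene by the ring), and enolisation of the cyclohexadienone restores the chromone and gives the C8 phenol. The closest known reaction type is the Dötz benzannulation of alkenyl- and heteroaryl(alkoxy)carbene chromium complexes with terminal alkynes; a 4-pyranon-3-yl carbene is an untested carbene partner in it, and an electron-rich terminal ynol ether is a demanding alkyne partner that tends to stop after insertion. The carbene carbon becomes C5 with its benzyloxy group, the alkyne carbons become C6 and C7, the CO carbon becomes C8, and pyranone C2 and C3 become C8a and C4a. No stereocentre is formed. The step needs regioselective insertion, and sterics (a terminal alkyne puts hydrogen next to the carbene carbon) and electronics (the nucleophilic β-carbon of the ynol ether attacks the electrophilic carbene carbon) point the same way, placing the alkoxy carbon next to C8. It also needs CO insertion to win over arrest at the inserted carbene and over five-ring closure, for which a coordinating solvent, moderate temperature and an alkoxy rather than amino carbene are chosen. Residual chromium is removed with air only, because an oxidant such as (NH4)2Ce(NO3)6 would turn the 5-benzyloxy-8-hydroxy ring into a quinone.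

Step 11
Reactants: 20 5-(benzyloxy)-2-[3,4-bis(benzyloxy)phenyl]-8-hydroxy-7-[2-(trimethylsilyl)ethoxy]-4H-chromen-4-one
Product: 21 5,8-bis(benzyloxy)-2-[3,4-bis(benzyloxy)phenyl]-7-[2-(trimethylsilyl)ethoxy]-4H-chromen-4-one
Conditions: BnBr, K2CO3, DMF, rt, Ar
Reagents that add atoms: benzyl bromide, BrCc1ccccc1
Why: Williamson etherification of the only free phenol; the carbon-bound O7 group cannot migrate to the neighbouring phenoxide, and argon protects the hydroquinone monoether from air in base.

Step 12
Reactants: 21 5,8-bis(benzyloxy)-2-[3,4-bis(benzyloxy)phenyl]-7-[2-(trimethylsilyl)ethoxy]-4H-chromen-4-one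
Product: 22 5,8-bis(benzyloxy)-2-[3,4-bis(benzyloxy)phenyl]-7-hydroxy-4H-chromen-4-one
Conditions: Bu4NF, DMF, 60 °C; then AcOH
Reagents that add atoms: none
Why: Fluoride attack at silicon triggers β-elimination of ethene and expels the phenoxide, the known cleavage of aryl 2-(trimethylsilyl)ethyl ethers; the 7-oxide of a flavone is a vinylogous carboxylate and a good leaving group, and benzyl ethers are untouched.

Step 13
Reactants: 22 5,8-bis(benzyloxy)-2-[3,4-bis(benzyloxy)phenyl]-7-hydroxy-4H-chromen-4-one
Product: 23 sodium 5,8-bis(benzyloxy)-2-[3,4-bis(benzyloxy)phenyl]-4-oxo-4H-chromen-7-yl sulfate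
Conditions: SO3·pyridine, pyridine, 50 °C; then aq NaHCO3
Reagents that add atoms: sulfur trioxide–pyridine complex, O=S(=O)=O.c1ccncc1; sodium hydrogen carbonate, [Na+].OC([O-])=O
Why: O-Sulfonation of a phenol with an amine–sulfur trioxide complex, with only one hydroxyl available; exchange to the sodium salt removes pyridine, which would slow the hydrogenolysis that follows.

Step 14
Reactants: 23 sodium 5,8-bis(benzyloxy)-2-[3,4-bis(benzyloxy)phenyl]-4-oxo-4H-chromen-7-yl sulfate
Product: 24 8-hydroxyluteolin 7-sulfate (2-(3,4-dihydroxyphenyl)-5,8-dihydroxy-4-oxo-4H-chromen-7-yl hydrogen sulfate)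
Conditions: H2 (1 atm), Pd/C, THF/MeOH, rt; then HCl (1.0 equiv), MeOH/H2O, 0 °C, Ar; Sephadex LH-20
Reagents that add atoms: none
Why: Hydrogenolysis of aryl benzyl ethers in the presence of an aryl sulfate salt is established for flavonoid sulfates and leaves the chromone double bond alone at atmospheric pressure; one equivalent of acid in the cold, under argon, sets the hydrogen sulfate free without hydrolysing it or exposing the hydroquinone to air in base.

## Compound list

1 | 3,4-bis(benzyloxy)benzoic acid | O=C(O)c1ccc(OCc2ccccc2)c(OCc2ccccc2)c1 | starting material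
2 | 3,4-bis(benzyloxy)benzoyl chloride | O=C(Cl)c1ccc(OCc2ccccc2)c(OCc2ccccc2)c1 | intermediate
3 | tert-butyl 3-oxobutanoate | CC(=O)CC(=O)OC(C)(C)C | starting material
4 | tert-butyl 2-[(dimethylamino)methylidene]-3-oxobutanoate (double-bond configuration not defined) | CN(C)C=C(C(C)=O)C(=O)OC(C)(C)C | intermediate
5 | tert-butyl 5-[3,4-bis(benzyloxy)phenyl]-2-[(dimethylamino)methylidene]-3,5-dioxopentanoate (double-bond configuration not defined) | CN(C)C=C(C(=O)OC(C)(C)C)C(=O)CC(=O)c1ccc(OCc2ccccc2)c(OCc2ccccc2)c1 | intermediate (not isolated)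
6 | tert-butyl 6-[3,4-bis(benzyloxy)phenyl]-4-oxo-4H-pyran-3-carboxylate | CC(C)(C)OC(=O)c1coc(-c2ccc(OCc3ccccc3)c(OCc3ccccc3)c2)cc1=O | intermediate
7 | 6-[3,4-bis(benzyloxy)phenyl]-4-oxo-4H-pyran-3-carboxylic acid | O=C(O)c1coc(-c2ccc(OCc3ccccc3)c(OCc3ccccc3)c2)cc1=O | intermediate
8 | 6-[3,4-bis(benzyloxy)phenyl]-4-oxo-4H-pyran-3-carbonyl chloride | O=C(Cl)c1coc(-c2ccc(OCc3ccccc3)c(OCc3ccccc3)c2)cc1=O | intermediate
9 | hexacarbonylchromium, Cr(CO)6 | O=C=[Cr](=C=O)(=C=O)(=C=O)(=C=O)=C=O | starting material
10 | disodium pentacarbonylchromate, Na2Cr(CO)5 | [Na+].[Na+].O=C=[Cr-2](=C=O)(=C=O)(=C=O)=C=O | intermediate (not isolated)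
11 | sodium pentacarbonyl{[6-(3,4-bis(benzyloxy)phenyl)-4-oxo-4H-pyran-3-yl]carbonyl}chromate | [Na+].[O-]C(c1coc(-c2ccc(OCc3ccccc3)c(OCc3ccccc3)c2)cc1=O)=[Cr](=C=O)(=C=O)(=C=O)(=C=O)=C=O | intermediate (not isolated)
12 | tetramethylammonium pentacarbonyl{[6-(3,4-bis(benzyloxy)phenyl)-4-oxo-4H-pyran-3-yl]carbonyl}chromate | C[N+](C)(C)C.[O-]C(c1coc(-c2ccc(OCc3ccccc3)c(OCc3ccccc3)c2)cc1=O)=[Cr](=C=O)(=C=O)(=C=O)(=C=O)=C=O | intermediate
13 | pentacarbonyl{(acetyloxy)[6-(3,4-bis(benzyloxy)phenyl)-4-oxo-4H-pyran-3-yl]methylidene}chromium | CC(=O)OC(c1coc(-c2ccc(OCc3ccccc3)c(OCc3ccccc3)c2)cc1=O)=[Cr](=C=O)(=C=O)(=C=O)(=C=O)=C=O | intermediate (not isolated)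
14 | pentacarbonyl{(benzyloxy)[6-(3,4-bis(benzyloxy)phenyl)-4-oxo-4H-pyran-3-yl]methylidene}chromium | O=c1cc(-c2ccc(OCc3ccccc3)c(OCc3ccccc3)c2)occ1C(OCc1ccccc1)=[Cr](=C=O)(=C=O)(=C=O)(=C=O)=C=O | intermediate
15 | 2-(trimethylsilyl)ethanol | C[Si](C)(C)CCO | starting material
16 | trichloroethylene | ClC=C(Cl)Cl | starting material
17 | [2-{[(E)-1,2-dichloroethenyl]oxy}ethyl](trimethyl)silane | C[Si](C)(C)CCO/C(Cl)=C\Cl | intermediate
18 | lithium [2-(trimethylsilyl)ethoxy]ethynide | [Li]C#COCC[Si](C)(C)C | intermediate (not isolated)
19 | [2-(ethynyloxy)ethyl](trimethyl)silane | C#COCC[Si](C)(C)C | intermediate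
20 | 5-(benzyloxy)-2-[3,4-bis(benzyloxy)phenyl]-8-hydroxy-7-[2-(trimethylsilyl)ethoxy]-4H-chromen-4-one | O=c1cc(-c2ccc(OCc3ccccc3)c(OCc3ccccc3)c2)oc2c(O)c(OCC[Si](C)(C)C)cc(OCc3ccccc3)c12 | intermediate
21 | 5,8-bis(benzyloxy)-2-[3,4-bis(benzyloxy)phenyl]-7-[2-(trimethylsilyl)ethoxy]-4H-chromen-4-one | O=c1cc(-c2ccc(OCc3ccccc3)c(OCc3ccccc3)c2)oc2c(OCc3ccccc3)c(OCC[Si](C)(C)C)cc(OCc3ccccc3)c12 | intermediate
22 | 5,8-bis(benzyloxy)-2-[3,4-bis(benzyloxy)phenyl]-7-hydroxy-4H-chromen-4-one | O=c1cc(-c2ccc(OCc3ccccc3)c(OCc3ccccc3)c2)oc2c(OCc3ccccc3)c(O)cc(OCc3ccccc3)c12 | intermediate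
23 | sodium 5,8-bis(benzyloxy)-2-[3,4-bis(benzyloxy)phenyl]-4-oxo-4H-chromen-7-yl sulfate | [Na+].O=c1cc(-c2ccc(OCc3ccccc3)c(OCc3ccccc3)c2)oc2c(OCc3ccccc3)c(OS(=O)(=O)[O-])cc(OCc3ccccc3)c12 | intermediate
24 | 8-hydroxyluteolin 7-sulfate | O=c1cc(-c2ccc(O)c(O)c2)oc2c(O)c(OS(=O)(=O)O)cc(O)c12 | target

## Step count and risks

Total: 14 steps. Longest linear sequence: 11 steps (step 1 or 2, then 3, 4, 5, 6, 7, 10, 11, 12, 13, 14). The ynol ether branch (steps 8 and 9) joins at step 10.

**Step 10 (key step, proposed new method).**
- **What may go wrong:** the ynol ether may insert into the chromium–carbene bond without the CO insertion that should follow, so that the sequence halts at a heteroatom-stabilised dienylcarbene. The electron-poor, possibly chelated carbene may also decompose before it loses CO, or closure may occur without CO to give a five-membered ring.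
- **Fallback (known chemistry), from 2 and 15 back to 21:**
  - Commercial 2',4',6'-trihydroxyacetophenone is C-aroylated with 2 through its lithium polyanion (LiN(SiMe3)2, THF, −78 °C) to give 1-[3,4-bis(benzyloxy)phenyl]-3-(2,4,6-trihydroxyphenyl)propane-1,3-dione F1.
  - Cyclodehydration (AcOH, trace H2SO4, 90 °C) gives 2-[3,4-bis(benzyloxy)phenyl]-5,7-dihydroxy-4H-chromen-4-one F2.
  - Mitsunobu etherification with 15 (PPh3, DIAD, THF) at the non-chelated 7-hydroxyl gives 2-[3,4-bis(benzyloxy)phenyl]-5-hydroxy-7-[2-(trimethylsilyl)ethoxy]-4H-chromen-4-one F3.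
  - Elbs persulfate oxidation (K2S2O8, aq KOH, pyridine, rt) para to the 5-hydroxyl gives potassium 2-[3,4-bis(benzyloxy)phenyl]-5-hydroxy-4-oxo-7-[2-(trimethylsilyl)ethoxy]-4H-chromen-8-yl sulfate F4.
  - Hydrolysis (dilute HCl, Na2SO3, 70 °C) gives 2-[3,4-bis(benzyloxy)phenyl]-5,8-dihydroxy-7-[2-(trimethylsilyl)ethoxy]-4H-chromen-4-one F5.
  - Double benzylation (BnBr, K2CO3, DMF, 60 °C) gives 21.

**Step 6.**
- **What may go wrong:** electron transfer from the strongly reducing pentacarbonylchromate dianion to the pyranone, or its conjugate addition at C2, may compete with acylation at chromium.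
- **Fallback, from 7 back to 12:**
  - Iododecarboxylation of 7 (N-iodosuccinimide, MeCN, 60 °C), of the kind known for electron-rich heteroaryl carboxylic acids, gives 2-[3,4-bis(benzyloxy)phenyl]-5-iodo-4H-pyran-4-one F6.
  - Iodine–magnesium exchange (i-PrMgCl·LiCl, THF, −40 °C), as used for 3-iodochromones, gives chlorido{6-[3,4-bis(benzyloxy)phenyl]-4-oxo-4H-pyran-3-yl}magnesium F7.
  - Addition of F7 to a CO ligand of 9, followed by Me4NBr, gives 12.

**Step 8.**
- **What may go wrong:** the potassium alkoxide of a β-silyl alcohol may fragment by Peterson-type loss of ethene before it adds to dichloroacetylene, and the small ether may be lost on isolation.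
- **Fallback, from 15 back to 19, replacing steps 8 and 9:**
  - Formylation of 15 (HCO2H, DCC, DMAP) gives 2-(trimethylsilyl)ethyl formate F8.
  - Dibromomethylenation of the formate (CBr4, PPh3, CH2Cl2) gives [2-(2,2-dibromoethenyloxy)ethyl](trimethyl)silane F9.
  - n-BuLi (2 equiv, Et2O, −78 °C) gives 18 by elimination and rearrangement, and methanol gives 19.

**Step 14.**
- **What may go wrong:** debenzylation may stall on the poorly soluble salt. The hydrogen sulfate may hydrolyse once set free, and the 5,8-hydroquinone and catechol may be oxidised by air during isolation.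
- **Fallback, from 22 back to 24:**
  - 22 is sulfated as a neutral diester (2,2,2-trichloroethyl chlorosulfate, Et3N, DMAP, THF) to give 5,8-bis(benzyloxy)-2-[3,4-bis(benzyloxy)phenyl]-4-oxo-4H-chromen-7-yl 2,2,2-trichloroethyl sulfate F10, which can be purified on silica.
  - Transfer hydrogenolysis (Pd/C, HCO2NH4, MeOH) removes the benzyl ethers and the trichloroethyl group together to give ammonium 2-(3,4-dihydroxyphenyl)-5,8-dihydroxy-4-oxo-4H-chromen-7-yl sulfate F11.
  - F11 is converted into 24 with one equivalent of HCl at 0 °C.

## Further compounds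

F1 | step 10 | 1-[3,4-bis(benzyloxy)phenyl]-3-(2,4,6-trihydroxyphenyl)propane-1,3-dione | O=C(CC(=O)c1c(O)cc(O)cc1O)c1ccc(OCc2ccccc2)c(OCc2ccccc2)c1
F2 | step 10 | 2-[3,4-bis(benzyloxy)phenyl]-5,7-dihydroxy-4H-chromen-4-one | O=c1cc(-c2ccc(OCc3ccccc3)c(OCc3ccccc3)c2)oc2cc(O)cc(O)c12
F3 | step 10 | 2-[3,4-bis(benzyloxy)phenyl]-5-hydroxy-7-[2-(trimethylsilyl)ethoxy]-4H-chromen-4-one | O=c1cc(-c2ccc(OCc3ccccc3)c(OCc3ccccc3)c2)oc2cc(OCC[Si](C)(C)C)cc(O)c12
F4 | step 10 | potassium 2-[3,4-bis(benzyloxy)phenyl]-5-hydroxy-4-oxo-7-[2-(trimethylsilyl)ethoxy]-4H-chromen-8-yl sulfate | [K+].O=c1cc(-c2ccc(OCc3ccccc3)c(OCc3ccccc3)c2)oc2c(OS(=O)(=O)[O-])c(OCC[Si](C)(C)C)cc(O)c12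
F5 | step 10 | 2-[3,4-bis(benzyloxy)phenyl]-5,8-dihydroxy-7-[2-(trimethylsilyl)ethoxy]-4H-chromen-4-one | O=c1cc(-c2ccc(OCc3ccccc3)c(OCc3ccccc3)c2)oc2c(O)c(OCC[Si](C)(C)C)cc(O)c12
F6 | step 6 | 2-[3,4-bis(benzyloxy)phenyl]-5-iodo-4H-pyran-4-one | O=c1cc(-c2ccc(OCc3ccccc3)c(OCc3ccccc3)c2)occ1I
F7 | step 6 | chlorido{6-[3,4-bis(benzyloxy)phenyl]-4-oxo-4H-pyran-3-yl}magnesium | O=c1cc(-c2ccc(OCc3ccccc3)c(OCc3ccccc3)c2)occ1[Mg]Cl
F8 | step 8 | 2-(trimethylsilyl)ethyl formate | O=COCC[Si](C)(C)C
F9 | step 8 | [2-(2,2-dibromoethenyloxy)ethyl](trimethyl)silane | BrC(Br)=COCC[Si](C)(C)C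
F10 | step 14 | 5,8-bis(benzyloxy)-2-[3,4-bis(benzyloxy)phenyl]-4-oxo-4H-chromen-7-yl 2,2,2-trichloroethyl sulfate | O=c1cc(-c2ccc(OCc3ccccc3)c(OCc3ccccc3)c2)oc2c(OCc3ccccc3)c(OS(=O)(=O)OCC(Cl)(Cl)Cl)cc(OCc3ccccc3)c12
F11 | step 14 | ammonium 2-(3,4-dihydroxyphenyl)-5,8-dihydroxy-4-oxo-4H-chromen-7-yl sulfate | [NH4+].O=c1cc(-c2ccc(O)c(O)c2)oc2c(O)c(OS(=O)(=O)[O-])cc(O)c12
A1 | alternative 1 | 7-(allyloxy)-5-(benzyloxy)-2-[3,4-bis(benzyloxy)phenyl]-4H-chromen-4-one | O=c1cc(-c2ccc(OCc3ccccc3)c(OCc3ccccc3)c2)oc2cc(OCC=C)cc(OCc3ccccc3)c12
A2 | alternative 1 | 3-[3,4-bis(benzyloxy)phenyl]propiolic acid | O=C(O)C#Cc1ccc(OCc2ccccc2)c(OCc2ccccc2)c1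
A3 | alternative 1 | 5-(allyloxy)-3-(benzyloxy)-2-(trimethylsilyl)phenyl trifluoromethanesulfonate | C=CCOc1cc(OCc2ccccc2)c([Si](C)(C)C)c(OS(=O)(=O)C(F)(F)F)c1
A4 | alternative 2 | 2-[3,4-bis(benzyloxy)phenyl]-5,8-dihydroxy-7-(4-methoxybenzyloxy)-4H-chromen-4-one | O=c1cc(-c2ccc(OCc3ccccc3)c(OCc3ccccc3)c2)oc2c(O)c(OCc3ccc(OC)cc3)cc(O)c12
A5 | alternative 2 | 4-{6-[3,4-bis(benzyloxy)phenyl]-4-oxo-4H-pyran-2-yl}-4-hydroxy-3-[(4-methoxybenzyl)oxy]cyclobut-2-en-1-one | O=C1C=C(OCc2ccc(OC)cc2)C1(O)c1cc(=O)cc(-c2ccc(OCc3ccccc3)c(OCc3ccccc3)c2)o1
A6 | alternative 3 | 7-(allyloxy)-2-[3,4-bis(benzyloxy)phenyl]-5,8-dihydroxy-4H-chromen-4-one | O=c1cc(-c2ccc(OCc3ccccc3)c(OCc3ccccc3)c2)oc2c(O)c(OCC=C)cc(O)c12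
A7 | alternative 3 | 1-[4-(allyloxy)-2,5-dimethoxyphenyl]-3-[3,4-bis(benzyloxy)phenyl]propane-1,3-dione | C=CCOc1cc(OC)c(C(=O)CC(=O)c2ccc(OCc3ccccc3)c(OCc3ccccc3)c2)cc1OC
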